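## The problem

Target 24 is a (2S)-flavanone whose ring A is a phloroglucinol nucleus with five substituents: oxygen at C5, C7 and C8a, the carbonyl carbon on C4a and a ten-carbon chain on C8. The three ring A oxygens must therefore be told apart, and the chain must be placed on the one carbon that lies between O7 and the ring oxygen O1. The chain is a hydrated lavandulyl group whose single stereocentre (C2'', R) carries an isopropenyl group and is insulated from ring A by the C1'' methylene. It is too far from C2 for either centre to direct the other, so C2'' is best taken from the chiral pool and C2 must be set by a catalyst. A failure at C2 gives an epimer that differs only through the remote chain and will be hard to remove. Several groups are fragile: the C2–O1 bond is a para-hydroxybenzylic ether β to the ketone and opens to a chalcone under base, and the tertiary alcohol and isopropenyl group beside the C7 phenol ionise, eliminate or cyclise to a chroman under strong acid. The enabling feature is ring C itself. Its O1–C2 and C3–C4 bonds flank the two-carbon unit C2–C3, which can arrive intact as the vinyl group of a ring B styrene, while O1–C8a–C4a–C4 is the heterodiene of an ortho-quinone methide that a ring A salicylaldehyde can release. The 5,7-dioxygenation stabilises charge at C4 and the 4'-hydroxyl and 2'-methoxy groups stabilise it at C2, but C4 emerges as an ether and must be oxidised to the ketone afterwards.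

## Retrosynthesis

**Endgame, no skeletal cut (24 back to 19).** The three phenols of 24 are unmasked last from the tris(methoxymethyl) ether 22. The C4 ketone of 22 comes from the flavan-4-ol 21, and 21 from solvolysis of the 4-methoxyflavan 20. Compound 20 is the ring B methoxymethyl ether of the cycloadduct 19. The ring B phenol is capped only after it has served as the catalyst handle, because a free para-hydroxybenzylic ether at C2 is the part most exposed to oxidants and to ionisation in the redox steps. Asked of the forward steps: acid mild enough to exchange the doubly activated C4 ether without touching C2 or the acetals, and a final deprotection that spares the tertiary alcohol.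

**Ring C (19 to 14 and 16).** The O1–C2 and C3–C4 bonds are cut together. This removes the ring and both new stereocentres in one operation and leaves two fragments of unequal size: the salicylaldehyde 14, which holds the whole of ring A and the chain, and the small styrene 16. The neighbouring cuts (chalcone C2–O1 closure, or C2–aryl bond formation on a chromone) would need ring A as an acetophenone and a separate asymmetric step. The forward reaction must generate the 4-methoxy ortho-quinone methide 18 from 14 through acetal 17 under a chiral Brønsted acid, add 16 with the correct face at C2, and use only the C8a oxygen for closure. The last point is secured by capping O5 and O7 in 14.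

**Chain to ring A (14 to 11 and 8).** The C8–C1'' bond is cut to the aryl iodide 11 and the primary alkyl iodide 8, joined through the alkylzinc 12 in a Negishi coupling. An sp3–sp2 coupling is preferred to alkylation of an aryl anion, which would invite elimination across the allylic β-hydrogen of 8. It is also preferred to acylation or reduction sequences, which would place a carbonyl next to C2''. The forward reaction must tolerate the aldehyde and cope with a di-ortho-substituted iodide. The tertiary alcohol is masked as a trimethylsilyl ether for the zinc chemistry only.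

**Ring A (11 to 10 to 9).** The iodide 11 derives from 10 by iodination ortho to the one free, chelated phenol. Compound 10 derives from 2,4,6-trihydroxybenzaldehyde 9 by capping the two hydroxyls that are not held by the aldehyde. The free phenol that directs the iodine is the same oxygen that later becomes O1, so no further differentiation of the three oxygens is needed.

**Chain (8 to 1).** Silyl ether 8 comes from alcohol 7, and 7 from methyl addition to ketone 6. The C–I bond of 6 is traced to the carboxyl group of acid 4, with excision of one carbon. Acid 4 comes from aldehyde 3, and 3 from oxidative opening of the ring alkene of (R)-limonene 1 via epoxide 2. The limonene stereocentre becomes C2'' with its isopropenyl group in place and is never α to a carbonyl, so it cannot epimerise. The price is the one-carbon excision, which is accepted because it is a single operation on a robust acid.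

**Ring B (16 to 15).** The vinyl group of 16 is cut at the C=C bond to the commercial aldehyde 15 by methylenation.

## Roads not taken

Alternative 1: The cut is the C1''–C2'' bond. A base releases the ring A ortho-quinone methide from sulfone A2, and the enamine formed from aldehyde A3 and a chiral secondary amine adds to its methylene. The phenol then closes onto the aldehyde carbon to give the chroman-2-ol A1 with C2'' set. Merits: C2'' is made by catalysis, no carbon has to be excised, and no palladium coupling at a crowded arene is needed. Weak points for this target: the lactol carbon of A1 still has to become the isopropenyl group by methyl addition, oxidation and methylenation, through a methyl ketone that is α to C2'' and can epimerise. After that ring A still lacks C4, and ring C and C2 are untouched. In chain construction this road is arguably better than the chosen one, since it avoids the radical decarboxylation and the one-carbon loss. The chosen plan sets against it a stereocentre that is configurationally safe throughout and a key step that delivers ring C and C2. Alternative 1 would have to borrow that step or find another, and would be several steps longer.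

Alternative 2: The cut runs through ring A (C8a–C8 and C7–C6). Heating siloxyalkyne A5 with cyclobutenone A6 gives, through a vinylketene, a cyclobutenone and a dienylketene, the phenol A4. In A4 the chain lies between a free hydroxyl and a silyl ether, and the third oxygen carries a different group. Merits: the position of the chain and the distinction of all three oxygens are fixed by construction, which is better than the chosen plan's reliance on a regioselective iodination and a hindered coupling. Weak points: A5 needs the same chain from 1 plus a homologation to the ynol ether. The thermal cascade must tolerate the isopropenyl group. A4 still lacks the C4 carbon, and nothing of ring C or C2 is made. The chosen plan answers with a shorter ring A sequence from 9 (three steps to 14) and uses the chelated phenol for the same differentiation.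

Alternative 3: The cut is the C2–C3 bond. The diazomethyl ketone A8, under a chiral dirhodium tetracarboxylate, forms a carbene that inserts into a benzylic C–H bond of the ortho aryl benzyl ether and gives the silyl-protected flavanone A7 directly. Merits: the ring closes at the ketone oxidation level, so the three redox and exchange steps of the chosen plan disappear, and the all-silyl protection comes off with fluoride rather than acid. In endgame economy this road is better. Weak points: the ether oxygen is five atoms from the carbene and should form an oxonium ylide that undergoes benzyl shift to a benzofuranone in competition with the six-membered insertion. Acceptor-only carbenes give modest enantiocontrol in such insertions. A8 requires ring A as an aryl ketone with the full chain, O-benzylation of the hindered O1 and a diazo transfer. The chosen plan sets against this a polar ring closure whose racemic form is established and has no ylide diversion, at the cost of a longer endgame.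

Key step: step 11

Assumptions: the sense of induction of the chiral phosphoric acid in step 11 cannot be predicted with confidence. The (R)-catalyst is written, and its antipode is to be used if a model reaction shows the opposite preference. Epoxide 2 is carried as its cis/trans mixture, since both epoxide carbons become carbonyl groups.

## Route

Step 1
Reactants: 1 (R)-(+)-limonene
Product: 2 (4R)-1-methyl-4-(prop-1-en-2-yl)-7-oxabicyclo[4.1.0]heptane (cis/trans epoxide mixture)
Conditions: mCPBA (1.0 equiv), NaHCO3, CH2Cl2, 0 °C
Reagents that add atoms: 3-chloroperoxybenzoic acid (mCPBA), O=C(OO)c1cccc(Cl)c1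
Why: Prilezhaev epoxidation; the trisubstituted ring alkene is more nucleophilic than the 1,1-disubstituted isopropenyl group, so one equivalent of peracid at 0 °C should react there selectively, and the stereocentre is untouched.

Step 2
Reactants: 2 (4R)-limonene 1,2-oxide
Product: 3 (3R)-6-oxo-3-(prop-1-en-2-yl)heptanal
Conditions: H5IO6 (1.1 equiv), THF/H2O, 0 °C → rt
Reagents that add atoms: water, O
Why: Acid-promoted epoxide hydrolysis and Malaprade glycol cleavage in one flask, a known opening of limonene oxide; the stereocentre is β to the aldehyde and γ to the ketone and cannot enolise away.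

Step 3
Reactants: 3 (3R)-6-oxo-3-(prop-1-en-2-yl)heptanal
Product: 4 (3R)-6-oxo-3-(prop-1-en-2-yl)heptanoic acid
Conditions: NaClO2, NaH2PO4, 2-methyl-2-butene, t-BuOH/H2O, 0 °C → rt
Reagents that add atoms: sodium chlorite, [Na+].[O-]Cl=O
Why: Pinnick oxidation of the aldehyde; the scavenger alkene intercepts hypochlorous acid before it can reach the isopropenyl group, and the ketone is inert.

Step 4
Reactants: 4 (3R)-6-oxo-3-(prop-1-en-2-yl)heptanoic acid
Product: 6 (5S)-5-(iodomethyl)-6-methylhept-6-en-2-one, via Barton ester 5 (not isolated)
Conditions: 1-hydroxypyridine-2(1H)-thione, DCC, CH2Cl2, 0 °C → rt, dark; then CHI3 (2 equiv), visible light, rt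
Reagents that add atoms: iodoform, IC(I)I
Why: Barton decarboxylative iodination. The primary radical takes iodine from iodoform much faster than it can close onto the substituted carbon of the isopropenyl group, and the diiodomethyl radical is consumed by the thiocarbonyl group. No bond at the stereocentre changes (the descriptor becomes S only because CH2I outranks isopropenyl).

Step 5
Reactants: 6 (5S)-5-(iodomethyl)-6-methylhept-6-en-2-one
Product: 7 (5S)-5-(iodomethyl)-2,6-dimethylhept-6-en-2-ol
Conditions: MeMgBr (1.2 equiv), THF, −78 °C; aq. NH4Cl at −78 °C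
Reagents that add atoms: methylmagnesium bromide, C[Mg]Br
Why: Grignard addition to the methyl ketone; an unactivated primary iodide does not react with the reagent at −78 °C without copper, and the cold quench prevents the alkoxide from displacing iodide.

Step 6
Reactants: 7 (5S)-5-(iodomethyl)-2,6-dimethylhept-6-en-2-ol
Product: 8 {[(5S)-5-(iodomethyl)-2,6-dimethylhept-6-en-2-yl]oxy}trimethylsilane
Conditions: 1-(trimethylsilyl)imidazole, CH2Cl2, rt
Reagents that add atoms: 1-(trimethylsilyl)imidazole, C[Si](C)(C)n1ccnc1
Why: Neutral silylation of a tertiary alcohol; it removes the only proton that would destroy the organozinc reagent of step 9.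

Step 7
Reactants: 9 2,4,6-trihydroxybenzaldehyde
Product: 10 2-hydroxy-4,6-bis(methoxymethoxy)benzaldehyde
Conditions: MOMCl (2.2 equiv), i-Pr2NEt, CH2Cl2, 0 °C → rt
Reagents that add atoms: chloromethyl methyl ether, COCCl
Why: Phenol O-alkylation; the hydroxyl that remains is hydrogen-bonded to the aldehyde and is the least nucleophilic, a standard differentiation of phloroglucinol aldehydes and ketones.

Step 8
Reactants: 10 2-hydroxy-4,6-bis(methoxymethoxy)benzaldehyde
Product: 11 2-hydroxy-3-iodo-4,6-bis(methoxymethoxy)benzaldehyde
Conditions: BnMe3N·ICl2 (1.05 equiv), NaHCO3, CH2Cl2/MeOH, rt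
Reagents that add atoms: benzyltrimethylammonium dichloroiodate, C[N+](C)(C)Cc1ccccc1.Cl[I-]Cl
Why: Electrophilic aromatic iodination; under buffered conditions the chelated free phenol directs ortho (C3), and the alternative position is flanked by two bulkier acetal ethers.

Step 9
Reactants: 8 {[(5S)-5-(iodomethyl)-2,6-dimethylhept-6-en-2-yl]oxy}trimethylsilane; 11 2-hydroxy-3-iodo-4,6-bis(methoxymethoxy)benzaldehyde
Product: 14 2-hydroxy-3-[(2R)-5-hydroxy-5-methyl-2-(prop-1-en-2-yl)hexyl]-4,6-bis(methoxymethoxy)benzaldehyde, via alkylzinc iodide 12 (not isolated), via silyl-protected aldehyde 13 (not isolated)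
Conditions: 8, Zn dust (BrCH2CH2Br/TMSCl-activated), LiCl, THF, 35 °C; 11, NaH (1.0 equiv), THF, 0 °C; combine, Pd(OAc)2 (3 mol %), SPhos (2-dicyclohexylphosphino-2′,6′-dimethoxybiphenyl, 6 mol %), THF/NMP, 45 °C; then 1 M aq. HCl, THF, 0 °C
Reagents that add atoms: none
Why: Negishi sp3–sp2 coupling. Zinc inserts into the primary C–I bond, the phenol of 11 is first converted to its sodium salt so that it cannot protonate 12, and the bulky biarylphosphine on zerovalent palladium favours oxidative addition at the di-ortho-substituted iodide and reductive elimination over β-hydride loss. The aldehyde is inert to an alkylzinc halide, and the acidic work-up cleaves the trimethylsilyl ether and returns the phenol.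

Step 10
Reactants: 15 4-hydroxy-2-methoxybenzaldehyde
Product: 16 4-ethenyl-3-methoxyphenol
Conditions: Ph3PCH3Br (2.5 equiv), KOt-Bu (2.4 equiv), THF, 0 °C → rt; aq. NH4Cl; used at once (trace of BHT)
Reagents that add atoms: methyltriphenylphosphonium bromide, C[P+](c1ccccc1)(c1ccccc1)c1ccccc1.[Br-]
Why: Wittig methylenation; the extra base carries the phenol as its phenoxide, as is usual for hydroxybenzaldehydes, and the vinylphenol is used immediately because it polymerises on storage.

Step 11
Reactants: 14 2-hydroxy-3-[(2R)-5-hydroxy-5-methyl-2-(prop-1-en-2-yl)hexyl]-4,6-bis(methoxymethoxy)benzaldehyde; 16 4-ethenyl-3-methoxyphenol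
Product: 19 4-{(2S,4S)-8-[(2R)-5-hydroxy-5-methyl-2-(prop-1-en-2-yl)hexyl]-4-methoxy-5,7-bis(methoxymethoxy)-3,4-dihydro-2H-chromen-2-yl}-3-methoxyphenol, via dimethyl acetal 17 (not isolated), via ortho-quinone methide 18 (not isolated)
Conditions: 14, HC(OMe)3 (1.5 equiv), (R)-3,3′-bis(2,4,6-triisopropylphenyl)-1,1′-binaphthalene-2,2′-diyl hydrogen phosphate (10 mol %), 4 Å MS, toluene, 0 °C; then 16 (1.5 equiv, slow addition), −40 → −10 °C; Et3N quench
Reagents that add atoms: trimethyl orthoformate, COC(OC)OC
Why: Acid-catalysed exchange with the orthoformate gives acetal 17, and loss of methanol gives the 4-methoxy ortho-quinone methide 18, held in its O-protonated oxocarbenium form as a hydrogen-bonded ion pair with the chiral phosphate. The terminal carbon of 16 attacks C4, and the benzylic cation at C2 (a protonated para-quinone methide stabilised by the 4-hydroxyl and 2-methoxy groups) is captured by the phenol oxygen, an asynchronous inverse-electron-demand oxa-(4+2) cycloaddition. The closest known reaction is the acid-catalysed union of salicylaldehydes, orthoformates and styrenes to 2,4-cis-4-alkoxyflavans; the catalyst control is modelled on chiral phosphoric acid-catalysed cycloadditions of ortho-quinone methides with hydroxystyrenes and is an extrapolation to this pair. Ring C closes as the six-membered ring of the (4+2) process, in the stepwise picture by 6-exo-trig addition of O1 to the C2 terminus of the transient para-quinone methide. C2 is set by the catalyst, whose phosphate bridges the styrene hydroxyl and the quinone methide so that one alkene face is presented; the remote chain centre has no influence. C4 follows from the endo, chair-like arrangement with aryl and methoxy both pseudo-equatorial (2,4-cis) and is erased in step 14, so only C2 has to be right. Regioselectivity comes from the donor-polarised styrene. Chemoselectivity comes from the capped O5 and O7 (only the C8a phenol can close) and from the isopropenyl group being far less nucleophilic and unable to reach C4. The weak acid at low temperature should leave the acetals and the tertiary alcohol alone.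

Step 12
Reactants: 19 4-{(2S,4S)-8-[(2R)-5-hydroxy-5-methyl-2-(prop-1-en-2-yl)hexyl]-4-methoxy-5,7-bis(methoxymethoxy)-3,4-dihydro-2H-chromen-2-yl}-3-methoxyphenol
Product: 20 (2S,4S)-8-[(2R)-5-hydroxy-5-methyl-2-(prop-1-en-2-yl)hexyl]-4-methoxy-2-[2-methoxy-4-(methoxymethoxy)phenyl]-5,7-bis(methoxymethoxy)-3,4-dihydro-2H-chromene
Conditions: MOMCl (1.3 equiv), i-Pr2NEt, CH2Cl2, 0 °C → rt
Reagents that add atoms: chloromethyl methyl ether, COCCl
Why: Phenol O-alkylation; the hindered tertiary alcohol does not compete. Capping the phenol turns the para-hydroxybenzylic C2 ether into an ordinary benzylic ether before the acid and oxidation steps.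

Step 13
Reactants: 20 (2S,4S)-4-methoxyflavan tris(methoxymethyl) ether
Product: 21 (2S)-8-[(2R)-5-hydroxy-5-methyl-2-(prop-1-en-2-yl)hexyl]-2-[2-methoxy-4-(methoxymethoxy)phenyl]-5,7-bis(methoxymethoxy)-3,4-dihydro-2H-chromen-4-ol (mixture of C4 epimers)
Conditions: PPTS (0.3 equiv), acetone/H2O (4:1), 35 °C, 0.01 M
Reagents that add atoms: water, O
Why: SN1 solvolysis of a benzylic ether whose cation is stabilised by three ring A oxygens; the C2 ether is far less activated, the aryl acetals need stronger acid, and dilution with excess water disfavours capture of the cation by another arene.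

Step 14
Reactants: 21 (2S)-flavan-4-ol tris(methoxymethyl) ether
Product: 22 (2S)-8-[(2R)-5-hydroxy-5-methyl-2-(prop-1-en-2-yl)hexyl]-2-[2-methoxy-4-(methoxymethoxy)phenyl]-5,7-bis(methoxymethoxy)-2,3-dihydro-4H-chromen-4-one
Conditions: Dess–Martin periodinane (1.3 equiv), NaHCO3, CH2Cl2, 0 °C → rt
Reagents that add atoms: none
Why: Dess–Martin oxidation of the secondary benzylic alcohol; both C4 epimers converge, the tertiary alcohol cannot be oxidised, and the buffered non-basic medium should not open the flavanone at C2.

Step 15
Reactants: 22 (2S)-flavanone tris(methoxymethyl) ether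
Product: 24 (2S)-5,7-dihydroxy-2-(4-hydroxy-2-methoxyphenyl)-8-[(2R)-5-hydroxy-5-methyl-2-(prop-1-en-2-yl)hexyl]-2,3-dihydro-4H-chromen-4-one, via tetrakis(trimethylsilyl) ether 23 (not isolated)
Conditions: TMSOTf (8 equiv), 2,2′-bipyridyl (12 equiv), CH2Cl2, 0 °C → rt; then H2O/THF, citric acid, rt
Reagents that add atoms: none
Why: Silyl triflate and bipyridyl cleavage of aromatic methoxymethyl ethers; each aryl acetal is converted to an aryl silyl ether through a pyridinium salt under nearly neutral conditions, the tertiary alcohol is silylated in passing, and mild aqueous acid then hydrolyses all four silyl ethers. This avoids the hot mineral acid that would ionise the tertiary alcohol or cyclise the C7 phenol onto the isopropenyl group.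

## Compound list

1 | (R)-(+)-limonene, (4R)-1-methyl-4-(prop-1-en-2-yl)cyclohex-1-ene | C=C(C)[C@@H]1CCC(C)=CC1 | starting material
2 | (4R)-1-methyl-4-(prop-1-en-2-yl)-7-oxabicyclo[4.1.0]heptane (limonene 1,2-oxide, cis/trans mixture at the epoxide) | C=C(C)[C@@H]1CCC2(C)OC2C1 | intermediate
3 | (3R)-6-oxo-3-(prop-1-en-2-yl)heptanal | C=C(C)[C@H](CCC(C)=O)CC=O | intermediate
4 | (3R)-6-oxo-3-(prop-1-en-2-yl)heptanoic acid | C=C(C)[C@H](CCC(C)=O)CC(=O)O | intermediate
5 | 2-thioxopyridin-1(2H)-yl (3R)-6-oxo-3-(prop-1-en-2-yl)heptanoate (Barton ester, not isolated) | C=C(C)[C@H](CCC(C)=O)CC(=O)On1ccccc1=S | intermediate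
6 | (5S)-5-(iodomethyl)-6-methylhept-6-en-2-one | C=C(C)[C@H](CCC(C)=O)CI | intermediate
7 | (5S)-5-(iodomethyl)-2,6-dimethylhept-6-en-2-ol | C=C(C)[C@H](CCC(C)(C)O)CI | intermediate
8 | {[(5S)-5-(iodomethyl)-2,6-dimethylhept-6-en-2-yl]oxy}trimethylsilane | C=C(C)[C@H](CCC(C)(C)O[Si](C)(C)C)CI | intermediate
9 | 2,4,6-trihydroxybenzaldehyde | O=Cc1c(O)cc(O)cc1O | starting material
10 | 2-hydroxy-4,6-bis(methoxymethoxy)benzaldehyde | COCOc1cc(O)c(C=O)c(OCOC)c1 | intermediate
11 | 2-hydroxy-3-iodo-4,6-bis(methoxymethoxy)benzaldehyde | COCOc1cc(OCOC)c(C=O)c(O)c1I | intermediate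
12 | iodo[(2S)-5-methyl-2-(prop-1-en-2-yl)-5-(trimethylsilyloxy)hexyl]zinc (not isolated) | C=C(C)[C@H](CCC(C)(C)O[Si](C)(C)C)C[Zn]I | intermediate
13 | 2-hydroxy-4,6-bis(methoxymethoxy)-3-[(2R)-5-methyl-2-(prop-1-en-2-yl)-5-(trimethylsilyloxy)hexyl]benzaldehyde (not isolated) | C=C(C)[C@H](CCC(C)(C)O[Si](C)(C)C)Cc1c(OCOC)cc(OCOC)c(C=O)c1O | intermediate
14 | 2-hydroxy-3-[(2R)-5-hydroxy-5-methyl-2-(prop-1-en-2-yl)hexyl]-4,6-bis(methoxymethoxy)benzaldehyde | C=C(C)[C@H](CCC(C)(C)O)Cc1c(OCOC)cc(OCOC)c(C=O)c1O | intermediate
15 | 4-hydroxy-2-methoxybenzaldehyde | COc1cc(O)ccc1C=O | starting material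
16 | 4-ethenyl-3-methoxyphenol (4-hydroxy-2-methoxystyrene) | C=Cc1ccc(O)cc1OC | intermediate
17 | 2-(dimethoxymethyl)-6-[(2R)-5-hydroxy-5-methyl-2-(prop-1-en-2-yl)hexyl]-3,5-bis(methoxymethoxy)phenol (not isolated) | C=C(C)[C@H](CCC(C)(C)O)Cc1c(OCOC)cc(OCOC)c(C(OC)OC)c1O | intermediate
18 | 2-[(2R)-5-hydroxy-5-methyl-2-(prop-1-en-2-yl)hexyl]-6-(methoxymethylidene)-3,5-bis(methoxymethoxy)cyclohexa-2,4-dien-1-one (ortho-quinone methide, not isolated) | C=C(C)[C@H](CCC(C)(C)O)CC1=C(OCOC)C=C(OCOC)C(=COC)C1=O | intermediate
19 | 4-{(2S,4S)-8-[(2R)-5-hydroxy-5-methyl-2-(prop-1-en-2-yl)hexyl]-4-methoxy-5,7-bis(methoxymethoxy)-3,4-dihydro-2H-chromen-2-yl}-3-methoxyphenol (2,4-cis) | C=C(C)[C@H](CCC(C)(C)O)Cc1c(OCOC)cc(OCOC)c2c1O[C@H](c1ccc(O)cc1OC)C[C@@H]2OC | intermediate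
20 | (2S,4S)-8-[(2R)-5-hydroxy-5-methyl-2-(prop-1-en-2-yl)hexyl]-4-methoxy-2-[2-methoxy-4-(methoxymethoxy)phenyl]-5,7-bis(methoxymethoxy)-3,4-dihydro-2H-chromene | C=C(C)[C@H](CCC(C)(C)O)Cc1c(OCOC)cc(OCOC)c2c1O[C@H](c1ccc(OCOC)cc1OC)C[C@@H]2OC | intermediate
21 | (2S)-8-[(2R)-5-hydroxy-5-methyl-2-(prop-1-en-2-yl)hexyl]-2-[2-methoxy-4-(methoxymethoxy)phenyl]-5,7-bis(methoxymethoxy)-3,4-dihydro-2H-chromen-4-ol (mixture of C4 epimers) | C=C(C)[C@H](CCC(C)(C)O)Cc1c(OCOC)cc(OCOC)c2c1O[C@H](c1ccc(OCOC)cc1OC)CC2O | intermediate
22 | (2S)-8-[(2R)-5-hydroxy-5-methyl-2-(prop-1-en-2-yl)hexyl]-2-[2-methoxy-4-(methoxymethoxy)phenyl]-5,7-bis(methoxymethoxy)-2,3-dihydro-4H-chromen-4-one | C=C(C)[C@H](CCC(C)(C)O)Cc1c(OCOC)cc(OCOC)c2c1O[C@H](c1ccc(OCOC)cc1OC)CC2=O | intermediate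
23 | (2S)-2-[2-methoxy-4-(trimethylsilyloxy)phenyl]-8-[(2R)-5-methyl-2-(prop-1-en-2-yl)-5-(trimethylsilyloxy)hexyl]-5,7-bis(trimethylsilyloxy)-2,3-dihydro-4H-chromen-4-one (not isolated) | C=C(C)[C@H](CCC(C)(C)O[Si](C)(C)C)Cc1c(O[Si](C)(C)C)cc(O[Si](C)(C)C)c2c1O[C@H](c1ccc(O[Si](C)(C)C)cc1OC)CC2=O | intermediate
24 | (2S)-5,7-dihydroxy-2-(4-hydroxy-2-methoxyphenyl)-8-[(2R)-5-hydroxy-5-methyl-2-(prop-1-en-2-yl)hexyl]-2,3-dihydro-4H-chromen-4-one | C=C(C)[C@H](CCC(C)(C)O)Cc1c(O)cc(O)c2c1O[C@H](c1ccc(O)cc1OC)CC2=O | target

## Step count and least certain steps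

Total: 15 steps. Longest linear sequence: 12 steps (steps 1–6, 9, 11–15).

**Step 11 (key step).** The most likely failure is insufficient facial discrimination at C2: the para-hydroxyl handle binds the phosphate at a distance from the reacting vinyl terminus, and the quinone methide is flanked by bulky groups. Acid-induced oligomerisation of the vinylphenol and reversible reopening of the C2–O1 bond, which would erode the ratio, are the other concerns. Fallback: setting out from 14 and 16, the same union is run under an achiral acid (Sc(OTf)3 at low loading, the established form of the reaction). This should give the 2,4-cis flavan as a pair of diastereomers, 19 and its (2R,4R)-isomer F1. The pair is separated by preparative chromatography on a chiral stationary phase, so that C2 is controlled by separation instead of by the catalyst. The route is rejoined at 19.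

**Step 9.** Protonation of the alkylzinc by incompletely deprotonated phenol, slow oxidative addition at the electron-rich di-ortho-substituted iodide, and β-hydride elimination to a diene could each starve the coupling. Fallback: setting out from 8, copper-catalysed borylation (CuI, PPh3, LiOMe, bis(pinacolato)diboron, DMF) gives the pinacol boronate F3. KHF2 in aqueous methanol converts it, with loss of the silyl ether, into potassium trifluoro[(2S)-5-hydroxy-5-methyl-2-(prop-1-en-2-yl)hexyl]borate F4. Suzuki–Miyaura coupling of F4 with 11 (Pd(OAc)2, 2-dicyclohexylphosphino-2′,6′-diisopropoxybiphenyl, K2CO3, toluene/H2O, 80 °C) tolerates the free phenol, the aldehyde and the tertiary alcohol and returns to the route at 14.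

**Step 8.** Iodination may occur para to the phenol (between the two acetal ethers) or twice. Fallback: setting out from 9, iodination is done first (I2, NaHCO3, aqueous THF), while the two open ring positions are equivalent, and gives 2,4,6-trihydroxy-3-iodobenzaldehyde F2. Treatment with MOMCl (2.2 equiv) and i-Pr2NEt should then cap the para hydroxyl and the less hindered ortho hydroxyl. The hydroxyl wedged between iodine and the aldehyde stays free, as is known for 3-substituted phloroglucinol ketones. The route is rejoined at 11.

**Step 13.** The C4 cation may be captured by the nucleophilic C6 position of a second molecule (flavan dimerisation), lose a proton to a flav-3-ene, or the acid may begin to ionise C2. Fallback: setting out from 20, oxidation with DDQ in CH2Cl2/pH 7 buffer at 0 °C abstracts the C4 hydride of the benzylic methyl ether, and water collapses the oxocarbenium ion to the ketone. This reaches 22 directly and bypasses 21 and every free cation at C4.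

**Step 15.** The silyl triflate may ionise the tertiary centre (elimination, or chroman formation once O7 is free), the unactivated ring B acetal may cleave incompletely, and long exposure risks opening at C2. Fallback: setting out from 19, step 12 is omitted. Solvolysis as in step 13 gives the free-phenol flavan-4-ol F5, and MnO2 in CH2Cl2 oxidises it to the flavanone F6, which carries only the two ring A acetals. Both are activated by the C4 carbonyl and should fall to dilute HCl in methanol/THF at 0 °C → rt, returning to the route at 24.

## Further compounds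

F1 | step 11 | 4-{(2R,4R)-8-[(2R)-5-hydroxy-5-methyl-2-(prop-1-en-2-yl)hexyl]-4-methoxy-5,7-bis(methoxymethoxy)-3,4-dihydro-2H-chromen-2-yl}-3-methoxyphenol | C=C(C)[C@H](CCC(C)(C)O)Cc1c(OCOC)cc(OCOC)c2c1O[C@@H](c1ccc(O)cc1OC)C[C@H]2OC
F2 | step 8 | 2,4,6-trihydroxy-3-iodobenzaldehyde | O=Cc1c(O)cc(O)c(I)c1O
F3 | step 9 | trimethyl({(5S)-2,6-dimethyl-5-[(4,4,5,5-tetramethyl-1,3,2-dioxaborolan-2-yl)methyl]hept-6-en-2-yl}oxy)silane | C=C(C)[C@H](CCC(C)(C)O[Si](C)(C)C)CB1OC(C)(C)C(C)(C)O1
F4 | step 9 | potassium trifluoro[(2S)-5-hydroxy-5-methyl-2-(prop-1-en-2-yl)hexyl]borate | C=C(C)[C@H](CCC(C)(C)O)C[B-](F)(F)F.[K+]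
F0 | step 13 | none | none
F5 | step 15 | 4-{(2S)-4-hydroxy-8-[(2R)-5-hydroxy-5-methyl-2-(prop-1-en-2-yl)hexyl]-5,7-bis(methoxymethoxy)-3,4-dihydro-2H-chromen-2-yl}-3-methoxyphenol (mixture of C4 epimers) | C=C(C)[C@H](CCC(C)(C)O)Cc1c(OCOC)cc(OCOC)c2c1O[C@H](c1ccc(O)cc1OC)CC2O
F6 | step 15 | (2S)-2-(4-hydroxy-2-methoxyphenyl)-8-[(2R)-5-hydroxy-5-methyl-2-(prop-1-en-2-yl)hexyl]-5,7-bis(methoxymethoxy)-2,3-dihydro-4H-chromen-4-one | C=C(C)[C@H](CCC(C)(C)O)Cc1c(OCOC)cc(OCOC)c2c1O[C@H](c1ccc(O)cc1OC)CC2=O
A1 | alternative 1 | 5,7-bis(methoxymethoxy)-3-[3-methyl-3-(triethylsilyloxy)butyl]-3,4-dihydro-2H-chromen-2-ol (anomeric mixture, C3 set) | OC1Oc2cc(OCOC)cc(OCOC)c2C[C@H]1CCC(C)(C)O[Si](CC)(CC)CC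
A2 | alternative 1 | 3,5-bis(methoxymethoxy)-2-[(phenylsulfonyl)methyl]phenol | COCOc1cc(O)c(CS(=O)(=O)c2ccccc2)c(OCOC)c1
A3 | alternative 1 | 5-methyl-5-(triethylsilyloxy)hexanal | CC[Si](CC)(CC)OC(C)(C)CCCC=O
A4 | alternative 2 | 2-[(2R)-5-methyl-2-(prop-1-en-2-yl)-5-(triethylsilyloxy)hexyl]-3-(triisopropylsilyloxy)-5-[2-(trimethylsilyl)ethoxy]phenol | C=C(C)[C@H](CCC(C)(C)O[Si](CC)(CC)CC)Cc1c(O)cc(OCC[Si](C)(C)C)cc1O[Si](C(C)C)(C(C)C)C(C)C
A5 | alternative 2 | triisopropyl{[(4R)-7-methyl-4-(prop-1-en-2-yl)-7-(triethylsilyloxy)oct-1-yn-1-yl]oxy}silane | C=C(C)[C@H](CCC(C)(C)O[Si](CC)(CC)CC)CC#CO[Si](C(C)C)(C(C)C)C(C)C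
A6 | alternative 2 | 3-[2-(trimethylsilyl)ethoxy]cyclobut-2-en-1-one | O=C1CC(OCC[Si](C)(C)C)=C1
A7 | alternative 3 | (2S)-2-[2-methoxy-4-(triisopropylsilyloxy)phenyl]-8-[(2R)-5-methyl-2-(prop-1-en-2-yl)-5-(triethylsilyloxy)hexyl]-5,7-bis(triisopropylsilyloxy)-2,3-dihydro-4H-chromen-4-one | C=C(C)[C@H](CCC(C)(C)O[Si](CC)(CC)CC)Cc1c(O[Si](C(C)C)(C(C)C)C(C)C)cc(O[Si](C(C)C)(C(C)C)C(C)C)c2c1O[C@H](c1ccc(O[Si](C(C)C)(C(C)C)C(C)C)cc1OC)CC2=O
A8 | alternative 3 | 2-diazo-1-{2-{[2-methoxy-4-(triisopropylsilyloxy)phenyl]methoxy}-3-[(2R)-5-methyl-2-(prop-1-en-2-yl)-5-(triethylsilyloxy)hexyl]-4,6-bis(triisopropylsilyloxy)phenyl}ethan-1-one | C=C(C)[C@H](CCC(C)(C)O[Si](CC)(CC)CC)Cc1c(O[Si](C(C)C)(C(C)C)C(C)C)cc(O[Si](C(C)C)(C(C)C)C(C)C)c(C(=O)C=[N+]=[N-])c1OCc1ccc(O[Si](C(C)C)(C(C)C)C(C)C)cc1OC
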